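The slowness of amber after 4.00 min held me first: c(E), in percent of the G charged, stayed between 25.7% and 27.3% to the last reading, a spread of 1.6 percentage points against a scatter of 1 point. So I froze that plateau of readings and divided it by the X charged.

| flask | G | X | Q | remark | time |
|---|---|---|---|---|---|
| amber | 0.011 M | 1.3 equiv | 3.3 mM | run made earlier |  |
| green | 0.011 M | 4 equiv | 3.3 mM | run made earlier |  |
| eta | 0.011 M | 1.00 equiv | 3.30 mM |  | 10 min |
| zeta | 0.011 M | 1.50 equiv | 3.30 mM |  | 10 min |
| epsilon | 0.011 M | 3.00 equiv | 3.30 mM |  | 10 min |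

- amber (time / min: E / %, Z / %): 0.667: 7.5, 0.6; 2.00: 21.9, 1.8; 4.00: 27.3, 0; 5.00: 26.8, 2.6; 8.00: 25.7, 2.0; 10.0: 26.3, 0.6
- green (time / min: E / %, Z / %): 0.667: 36.0, 2.5; 2.00: 61.3, 8.7; 4.00: 56.2, 15.8; 5.00: 52.5, 21.2; 8.00: 40.3, 32.1; 10.0: 34.0, 35.5

(standard deviation of a reading: 1 percentage point)

- amount of E at the end, in percent of the G charged, for each flask in turn (eta, zeta, epsilon)

I called the result s, the plateau yield per equivalent, the percent of the G charged standing as E for each equivalent of X:

s = mean c(E) from 4.00 min on / 1.3 equiv = 20.4%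

Then I tested whether this one number was enough. On green it gave 81.6%, but green read 34.0% at 10.0 min, and its highest reading of E was 61.3%. Its Z reached 35.5%, more than the 0.6% of amber at that time. So s failed on green, and I trusted it for the low charges and doubted it for the high one:

eta: s × 1.00 equiv = 20.4%
zeta: s × 1.50 equiv = 30.6%
epsilon: s × 3.00 equiv = 61.2%

The forecast differed from my figures at each point, giving 5%, 44% and 50%, on the ground that “only the excess builds E”.

The flasks gave 15.7% in eta, 33.2% in zeta and 48.8% in epsilon.

    E + Q → J (k = 1.10 L mol⁻¹ s⁻¹)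
    X + E → Z + L (k = 0.0580 L mol⁻¹ s⁻¹)
    X + D → E + L (k = 1.30 L mol⁻¹ s⁻¹)
    G + X → D + L (k = 0.630 L mol⁻¹ s⁻¹)

In eta at 10.0 min, E was going to J 110 times as fast as to Z, while X, the limiting reagent there, stood at 1.68% of its charge. In zeta, s gave 30.6% against 33.2%, with X at 4.04% of its charge. In epsilon, s gave 12 points more than the flask, which held X at 27.0% of its charge and Z at 20.8%.

The earlier runs and the new flask were computed for an exercise; scatter was added.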